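**Retrosynthetic overview**
1. Feature: in ring A (C4a–C5–C6–C7–C8–C8a) only C6 carries hydrogen. C5, C7, C8 and C8a (lactone O1) carry oxygen, and C4a carries carbon (C4). C5–C6–C7–C8 therefore has the oxygen pattern of a 4-methoxyacetoacetate dienolate, and C4a–C8a with C4 attached has that of an aroylalkyne.
2. Endgame disconnections: 3'-OH from 3'-OBn; pyranone ring C (O1–C2 and C3=C4) from a 2-hydroxybenzophenone and a two-carbon ylide; C8a–OH from C8a–Br; C5–OMe from C5–OH.
3. Key disconnection: C4a–C5 and C8–C8a of ring A, a [4+2] retron once methanol is added back. This gives 1,3,4-trimethoxy-1-(trimethylsilyloxy)butadiene and a bromoethynyl aryl ketone. The bromine marks C8a, a site that electrophilic bromination of the finished ring would miss in favour of C6.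
4. The diene comes in two steps from methyl 4-methoxyacetoacetate. The dienophile comes in three steps from O-benzylisovanillin and ethynylmagnesium bromide.
5. Ring order: ring B (the 4-aryl group) is bought, ring A is built in step 6, and ring C is closed in step 9.

Key step: step 6

Assumption: 3-benzyloxy-4-methoxybenzaldehyde is taken as a catalogue compound, and the diene is drawn with the 4-methoxy group pointing outward, although a mixture of C3=C4 isomers would serve because both sp3 carbons of the cycloadduct become aromatic.

**Step 1**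
Reactants: 1 methyl 4-methoxyacetoacetate
Product: 2 methyl (E)-3,4-dimethoxybut-2-enoate
Conditions: HC(OMe)3 (2 equiv), H2SO4 (cat.), MeOH, 50 °C; distillation
Reagents that add atoms: trimethyl orthoformate, COC(OC)OC
Why: Orthoester-mediated O-methyl enol ether formation of a β-keto ester (ketalisation, then loss of methanol) should give the ester-conjugated C2=C3 enol ether as its thermodynamic E isomer, as it does with methyl acetoacetate.

**Step 2**
Reactants: 2 methyl (E)-3,4-dimethoxybut-2-enoate
Product: 4 (1Z,3Z)-1,3,4-trimethoxy-1-(trimethylsilyloxy)buta-1,3-diene, via lithium dienolate 3 (not isolated)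
Conditions: LiN(i-Pr)2 (commercial solution, 1.1 equiv), THF, −78 °C; Me3SiCl (1.3 equiv), −78 → 0 °C; pentane, filtration under N2, bulb-to-bulb distillation
Reagents that add atoms: chlorotrimethylsilane, C[Si](C)(C)Cl
Why: Carbonyl-directed γ-deprotonation of the CH2OMe group, which lies cis to the ester, gives the extended dienolate 3, and the hard silyl chloride traps it on oxygen (vinylketene silyl acetal formation), the standard access to 1,3-dimethoxy-1-silyloxybutadienes.

**Step 3**
Reactants: 5 3-benzyloxy-4-methoxybenzaldehyde; 6 ethynylmagnesium bromide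
Product: 7 rac-1-(3-benzyloxy-4-methoxyphenyl)prop-2-yn-1-ol
Conditions: THF, 0 → 23 °C; sat. aq. NH4Cl
Reagents that add atoms: none
Why: Grignard 1,2-addition of the acetylide to the aldehyde; the carbinol centre forms racemic, needs no control and is erased in step 4.

**Step 4**
Reactants: 7 rac-1-(3-benzyloxy-4-methoxyphenyl)prop-2-yn-1-ol
Product: 8 1-(3-benzyloxy-4-methoxyphenyl)prop-2-yn-1-one
Conditions: activated MnO2 (12 equiv), CH2Cl2, 23 °C
Reagents that add atoms: none
Why: MnO2 oxidation of an alcohol that is both benzylic and propargylic is fast and neutral and leaves the terminal alkyne and the benzyl ether untouched.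

**Step 5**
Reactants: 8 1-(3-benzyloxy-4-methoxyphenyl)prop-2-yn-1-one
Product: 9 1-(3-benzyloxy-4-methoxyphenyl)-3-bromoprop-2-yn-1-one
Conditions: NBS (1.1 equiv), AgNO3 (10 mol %), acetone, 23 °C, dark
Reagents that add atoms: N-bromosuccinimide, O=C1CCC(=O)N1Br
Why: Silver-catalysed electrophilic bromination of a terminal alkyne (a silver acetylide attacked by NBS) is established for aryl ethynyl ketones, and the acyl-deactivated ring B and the benzylic CH2 should not react under neutral conditions in the dark.

**Step 6**
Reactants: 4 (1Z,3Z)-1,3,4-trimethoxy-1-(trimethylsilyloxy)buta-1,3-diene; 9 1-(3-benzyloxy-4-methoxyphenyl)-3-bromoprop-2-yn-1-one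
Product: 12 (3-benzyloxy-4-methoxyphenyl)(2-bromo-6-hydroxy-3,4-dimethoxyphenyl)methanone, via cyclohexa-1,4-diene cycloadduct 10 (not isolated), via aryl trimethylsilyl ether 11 (not isolated)
Conditions: 4 (1.8 equiv), PhMe, 0 → 60 °C, N2, base-washed glassware, no Lewis acid; then 1 M HCl–THF, 23 °C
Reagents that add atoms: none
Why: This is a normal-electron-demand, strongly asynchronous Diels–Alder reaction: the three donors on C1 and C3 of 4 outweigh the opposed push of the 4-methoxy group and make the CH(OMe) terminus the nucleophilic end, which bonds to the bromine-bearing β-carbon of ynone 9 (C8–C8a) while the ketene-acetal carbon bonds to the α-carbon (C4a–C5), giving 1,4-cyclohexadiene 10. Ionisation of the mixed ketal at C5 and loss of the doubly allylic C8–H expel methanol to give aryl silyl ether 11, which the acid work-up cleaves to phenol 12, held by a hydrogen bond to the ketone. The closest known reaction type is the Diels–Alder benzannulation of 1-alkoxy-1-silyloxy-1,3-dienes with acetylenic ketones and esters, together with the use of 3-bromopropiolates and bromoethynyl ketones as [4+2] dienophiles. Ring A, the only ring closed, forms by intermolecular [4+2] cycloaddition (two C–C bonds, six-membered carbocycle), and the two sp3 centres of 10 (C5 and C8, methoxy groups cis by suprafacial addition) are erased on aromatisation, so diene geometry and endo/exo preference do not matter and no stereocentre remains. The step needs regioselectivity, secured by the single carbonyl group that polarises the alkyne towards C8a, and chemoselectivity for ring closure over addition–elimination at C–Br, secured by the apolar solvent, the absence of any Lewis acid and the closeness of the two reacting ends once the first bond has formed. Should part of 10 lose trimethylsilanol in place of methanol, it gives 13 directly, and both products converge in step 7.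

**Step 7**
Reactants: 12 (3-benzyloxy-4-methoxyphenyl)(2-bromo-6-hydroxy-3,4-dimethoxyphenyl)methanone
Product: 13 (3-benzyloxy-4-methoxyphenyl)(2-bromo-3,4,6-trimethoxyphenyl)methanone
Conditions: MeI (3 equiv), K2CO3 (3 equiv), DMF, 50 °C
Reagents that add atoms: iodomethane, CI
Why: Williamson O-methylation, in which warm DMF and carbonate break the hydrogen bond of the chelated phenol to the ketone and no other acidic site is present.

**Step 8**
Reactants: 13 (3-benzyloxy-4-methoxyphenyl)(2-bromo-3,4,6-trimethoxyphenyl)methanone
Product: 14 (3-benzyloxy-4-methoxyphenyl)(2-hydroxy-3,4,6-trimethoxyphenyl)methanone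
Conditions: Pd2(dba)3 (2 mol %), tBuXPhos (8 mol %), KOH (4 equiv), 1,4-dioxane–H2O 1:1, 100 °C; then 1 M HCl
Reagents that add atoms: potassium hydroxide, [K+].[OH-]
Why: In this palladium-catalysed C–O cross-coupling of an aryl bromide with hydroxide, the ortho ketone speeds oxidative addition to zerovalent palladium and the bulky di-tert-butyl biarylphosphine drives C–O reductive elimination from Ar–Pd–OH even at a bromide flanked on both sides.

**Step 9**
Reactants: 14 (3-benzyloxy-4-methoxyphenyl)(2-hydroxy-3,4,6-trimethoxyphenyl)methanone; 15 ethyl (triphenyl-λ5-phosphanylidene)acetate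
Product: 17 4-(3-benzyloxy-4-methoxyphenyl)-5,7,8-trimethoxy-2H-chromen-2-one, via aryl phosphoranylideneacetate 16 (not isolated)
Conditions: 15 (2.5 equiv), xylenes, 140 °C
Reagents that add atoms: none
Why: This is the Wittig olefination with lactonisation known for 2-hydroxybenzophenones: hot acyl transfer from 15 to the phenol gives ylide ester 16, whose now intramolecular Wittig reaction with the crowded diaryl ketone forms C3=C4 inside the six-membered ring C, where only the lactone geometry is possible.

**Step 10**
Reactants: 17 4-(3-benzyloxy-4-methoxyphenyl)-5,7,8-trimethoxy-2H-chromen-2-one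
Product: 18 4-(3-hydroxy-4-methoxyphenyl)-5,7,8-trimethoxy-2H-chromen-2-one (3'-hydroxy-5,7,8,4'-tetramethoxy-4-phenylcoumarin)
Conditions: H2 (1 atm), 10% Pd/C, EtOAc–MeOH, 23 °C, stopped after one equivalent of H2
Reagents that add atoms: none
Why: Hydrogenolysis of the aryl benzyl ether at 1 atm should be much faster than saturation of the trisubstituted, aryl-conjugated C3=C4 bond of the coumarin, and the four methyl ethers are inert.

**Compound list**
1 | methyl 4-methoxyacetoacetate | COCC(=O)CC(=O)OC | starting material
2 | methyl (E)-3,4-dimethoxybut-2-enoate | COC/C(OC)=C\C(=O)OC | intermediate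
3 | lithium 1,3,4-trimethoxybuta-1,3-dien-1-olate (O–Li cis to C3, 4-OMe outward; not isolated) | CO/C=C(OC)/C=C(/OC)[O-].[Li+] | intermediate
4 | (1Z,3Z)-1,3,4-trimethoxy-1-(trimethylsilyloxy)buta-1,3-diene | CO/C=C(OC)/C=C(/OC)O[Si](C)(C)C | intermediate
5 | 3-benzyloxy-4-methoxybenzaldehyde | COc1ccc(C=O)cc1OCc1ccccc1 | starting material
6 | ethynylmagnesium bromide | C#C[Mg]Br | starting material
7 | rac-1-(3-benzyloxy-4-methoxyphenyl)prop-2-yn-1-ol (racemate, centre not defined) | COc1ccc(C(O)C#C)cc1OCc1ccccc1 | intermediate
8 | 1-(3-benzyloxy-4-methoxyphenyl)prop-2-yn-1-one | COc1ccc(C(=O)C#C)cc1OCc1ccccc1 | intermediate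
9 | 1-(3-benzyloxy-4-methoxyphenyl)-3-bromoprop-2-yn-1-one | O=C(C#CBr)c1ccc(OC)c(OCc2ccccc2)c1 | intermediate
10 | rac-(3-benzyloxy-4-methoxyphenyl)[2-bromo-3,4,6-trimethoxy-6-(trimethylsilyloxy)cyclohexa-1,4-dien-1-yl]methanone, 3-OMe and 6-OMe cis (one enantiomer drawn; not isolated) | CO[C@@]1(O[Si](C)(C)C)C=C(OC)[C@@H](OC)C(Br)=C1C(=O)c1ccc(OC)c(OCc2ccccc2)c1 | intermediate
11 | (3-benzyloxy-4-methoxyphenyl)[2-bromo-3,4-dimethoxy-6-(trimethylsilyloxy)phenyl]methanone (not isolated) | COc1cc(O[Si](C)(C)C)c(C(=O)c2ccc(OC)c(OCc3ccccc3)c2)c(Br)c1OC | intermediate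
12 | (3-benzyloxy-4-methoxyphenyl)(2-bromo-6-hydroxy-3,4-dimethoxyphenyl)methanone | O=C(c1ccc(OC)c(OCc2ccccc2)c1)c1c(Br)c(OC)c(OC)cc1O | intermediate
13 | (3-benzyloxy-4-methoxyphenyl)(2-bromo-3,4,6-trimethoxyphenyl)methanone | O=C(c1ccc(OC)c(OCc2ccccc2)c1)c1c(Br)c(OC)c(OC)cc1OC | intermediate
14 | (3-benzyloxy-4-methoxyphenyl)(2-hydroxy-3,4,6-trimethoxyphenyl)methanone | O=C(c1ccc(OC)c(OCc2ccccc2)c1)c1c(O)c(OC)c(OC)cc1OC | intermediate
15 | ethyl (triphenyl-λ5-phosphanylidene)acetate | CCOC(=O)C=P(c1ccccc1)(c1ccccc1)c1ccccc1 | starting material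
16 | 2-(3-benzyloxy-4-methoxybenzoyl)-3,5,6-trimethoxyphenyl (triphenyl-λ5-phosphanylidene)acetate (not isolated) | O=C(C=P(c1ccccc1)(c1ccccc1)c1ccccc1)Oc1c(OC)c(OC)cc(OC)c1C(=O)c1ccc(OC)c(OCc2ccccc2)c1 | intermediate
17 | 4-(3-benzyloxy-4-methoxyphenyl)-5,7,8-trimethoxy-2H-chromen-2-one | COc1ccc(-c2cc(=O)oc3c(OC)c(OC)cc(OC)c23)cc1OCc1ccccc1 | intermediate
18 | 4-(3-hydroxy-4-methoxyphenyl)-5,7,8-trimethoxy-2H-chromen-2-one | COc1ccc(-c2cc(=O)oc3c(OC)c(OC)cc(OC)c23)cc1O | target

**Step count**
Total step count: 10.
Longest linear sequence: 8 steps (steps 3–10, from 5 to 18). The two-step diene branch joins at step 6.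

**Steps most likely to fail**

1. Step 6.
   - What may go wrong: after the first C–C bond has formed, bromide may leave before the second bond closes, which amounts to alkynylation of the diene terminus. The bromosilane so released may then catalyse more conjugate addition and decay of the diene. The bond between two substituted carbons may also form too slowly next to thermal decay of the bromoalkynone.
   - Fallback: ring A is bought instead of built. The fallback sets out from aldehyde 5. Purchased 1,2,3,5-tetramethoxybenzene is lithiated between two methoxy groups (n-BuLi, THF, 0 °C) to 2,3,4,6-tetramethoxyphenyllithium F1. F1 adds to 5 to give rac-(3-benzyloxy-4-methoxyphenyl)(2,3,4,6-tetramethoxyphenyl)methanol F2. MnO2 in CH2Cl2 oxidises this doubly benzylic alcohol to (3-benzyloxy-4-methoxyphenyl)(2,3,4,6-tetramethoxyphenyl)methanone F3. MgI2·OEt2 in warm toluene, chelated to the ketone, should cleave the more crowded ortho methyl ether, the one flanked by the carbonyl carbon and the 3-methoxy group, and spare the remote benzyl ether. The fallback comes back to the route at 14, so steps 6–8 fall away.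

2. Step 8.
   - What may go wrong: coupling may be slow at a C–Br bond flanked on both sides. The arylpalladium species may attack an ortho C–H of ring B and close a five-membered ring. The C–Br bond may also be reduced.
   - Fallback: a C–B bond is made first and oxidised afterwards. The fallback sets out from 13. Borylation with pinacolborane (PdCl2(MeCN)2, SPhos, Et3N, 1,4-dioxane, 80 °C) is suited to 2,6-disubstituted aryl bromides and runs without hydroxide or carboxylate base. It gives (3-benzyloxy-4-methoxyphenyl)[3,4,6-trimethoxy-2-(4,4,5,5-tetramethyl-1,3,2-dioxaborolan-2-yl)phenyl]methanone F4. Mild oxidation with NaBO3·4H2O in THF–H2O at 23 °C brings the fallback back to the route at 14.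

3. Step 9.
   - What may go wrong: acyl transfer to the hindered, hydrogen-bonded phenol may be sluggish. The stabilised ylide may attack a ketone with two ortho substituents only slowly, so that the ylide decays at 140 °C first.
   - Fallback: the two events are separated and a more nucleophilic phosphonate carbanion is used. The fallback sets out from 14. Acylation with diethylphosphonoacetic acid (EDC·HCl, DMAP, CH2Cl2, 23 °C) gives 2-(3-benzyloxy-4-methoxybenzoyl)-3,5,6-trimethoxyphenyl 2-(diethoxyphosphoryl)acetate F5. An intramolecular Horner–Wadsworth–Emmons reaction (LiCl, DBU, MeCN, 23 → 50 °C) closes ring C, and the fallback comes back to the route at 17.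

**Further compounds**
F1 | step 6 | 2,3,4,6-tetramethoxyphenyllithium | [Li]c1c(OC)cc(OC)c(OC)c1OC
F2 | step 6 | rac-(3-benzyloxy-4-methoxyphenyl)(2,3,4,6-tetramethoxyphenyl)methanol | COc1ccc(C(O)c2c(OC)cc(OC)c(OC)c2OC)cc1OCc1ccccc1
F3 | step 6 | (3-benzyloxy-4-methoxyphenyl)(2,3,4,6-tetramethoxyphenyl)methanone | COc1ccc(C(=O)c2c(OC)cc(OC)c(OC)c2OC)cc1OCc1ccccc1
F4 | step 8 | (3-benzyloxy-4-methoxyphenyl)[3,4,6-trimethoxy-2-(4,4,5,5-tetramethyl-1,3,2-dioxaborolan-2-yl)phenyl]methanone | COc1ccc(C(=O)c2c(OC)cc(OC)c(OC)c2B3OC(C)(C)C(C)(C)O3)cc1OCc1ccccc1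
F5 | step 9 | 2-(3-benzyloxy-4-methoxybenzoyl)-3,5,6-trimethoxyphenyl 2-(diethoxyphosphoryl)acetate | CCOP(=O)(OCC)CC(=O)Oc1c(OC)c(OC)cc(OC)c1C(=O)c1ccc(OC)c(OCc2ccccc2)c1
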